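**Retrosynthetic overview**
1. 15 ⇒ 13: the C11–OAc bond is made last, by a new cobalt-hydride hydroacetoxylation of the isopropenyl group (key C–O step).
2. 13 ⇒ 12: the C8–O ester bond comes from a Mitsunobu inversion with methacrylic acid. 12 ⇒ 10: the cyclopentenone comes from alkyne hydration and aldol condensation.
3. 10 ⇒ 7: the C7–C11 bond comes from copper-catalysed addition anti to O8. 7 ⇒ 5: the first C8–O bond comes from a vinylogous Rubottom oxidation, so O8 relays stereochemistry from C10 to C7.
4. 5 ⇒ 2 + 3: catalytic asymmetric methyl addition followed by propargylation. 2 ⇒ cycloheptanone 1.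
5. Ring order: the seven-membered ring is bought (1) and the five-membered ring is closed in step 5.

Assumption: guaiane numbering is used for positions (C8 carries the methacrylate, C11 the acetate, C10 the ring methyl, C1 is the ring-fusion CH), and β is the face of the C10 methyl group.

**Step 1**
Reactants: 1 cycloheptanone
Product: 2 cyclohepta-2,6-dien-1-one
Conditions: IBX (2.5 equiv), DMSO/PhF, 75 °C
Reagents that add atoms: none
Why: IBX dehydrogenation of a ketone through its enol acts once on each side of the symmetric ketone and stops at the cross-conjugated dienone at this stoichiometry and temperature, and no stereocentre is formed.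

**Step 2**
Reactants: 2 cyclohepta-2,6-dien-1-one; 3 1-bromobut-2-yne
Product: 5 (6S,7R)-7-(but-2-yn-1-yl)-6-methylcyclohept-2-en-1-one, via methylzinc dienolate 4 (not isolated)
Conditions: Me2Zn (1.05 equiv), Cu(OTf)2 (2 mol %), binaphthol-derived N,N-bis(1-phenylethyl)phosphoramidite (4 mol %, the enantiomer that gives 6S), toluene, −25 °C; then 3, HMPA, Bu4NI (cat.), −25 to 0 °C
Reagents that add atoms: dimethylzinc C[Zn]C
Why: Copper-catalysed enantioselective conjugate addition (Feringa type) desymmetrises the dienone and sets C10 under catalyst control, the dienolate form shields the second enone from over-addition, and three-component trapping with the propargylic halide occurs anti to the new methyl group to set C1.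

**Step 3**
Reactants: 5 (6S,7R)-7-(but-2-yn-1-yl)-6-methylcyclohept-2-en-1-one
Product: 7 (4S,6S,7R)-7-(but-2-yn-1-yl)-4-hydroxy-6-methylcyclohept-2-en-1-one, via trimethylsilyl dienol ether 6 (not isolated)
Conditions: TMSOTf, Et3N, CH2Cl2, 0 °C to rt; then DMDO (acetone), −78 to −40 °C; aq. citric acid work-up
Reagents that add atoms: dimethyldioxirane CC1(C)OO1; trimethylsilyl triflate C[Si](C)(C)OS(=O)(=O)C(F)(F)F (silicon only in 6)
Why: In this vinylogous Rubottom oxidation, soft enolisation away from the hindered tertiary C1–H gives the linear dienol ether, and electrophilic oxygen enters at the γ-terminus C8 along the axial trajectory, trans to the equatorial C10 methyl, as in trans additions to 5-substituted cyclohexenones and the 6β-hydroxylation of steroidal dienol ethers, which gives the 8α alcohol.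

**Step 4**
Reactants: 7 (4S,6S,7R)-7-(but-2-yn-1-yl)-4-hydroxy-6-methylcyclohept-2-en-1-one
Product: 10 (2R,3S,5S,6R)-2-(but-2-yn-1-yl)-5-hydroxy-3-methyl-6-(prop-1-en-2-yl)cycloheptan-1-one, via trimethylsilyl ether 8 (not isolated), via bis-silyl enol ether 9 (not isolated)
Conditions: TMSCl, Et3N, THF, 0 °C; then CH2=C(CH3)MgBr (1.5 equiv), CuBr·SMe2 (10 mol %), TMSCl, HMPA, THF, −78 °C; then 1 M HCl, THF, 0 °C
Reagents that add atoms: isopropenylmagnesium bromide C=C(C)[Mg]Br; chlorotrimethylsilane C[Si](C)(C)Cl (silicon only in 8 and 9)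
Why: Copper-catalysed, TMSCl-accelerated conjugate addition of a Grignard reagent to a γ-silyloxy enone takes place anti to the adjacent silyloxy group, which places the isopropenyl group β at C7, and the acidic work-up removes both silyl groups.

**Step 5**
Reactants: 10 (2R,3S,5S,6R)-2-(but-2-yn-1-yl)-5-hydroxy-3-methyl-6-(prop-1-en-2-yl)cycloheptan-1-one
Product: 12 (5R,6S,8S,8aR)-6-hydroxy-3,8-dimethyl-5-(prop-1-en-2-yl)-4,5,6,7,8,8a-hexahydroazulen-2(1H)-one, via 1,4-diketone 11 (not isolated)
Conditions: NaAuCl4·2H2O (2 mol %), MeOH/H2O 10:1, 50 °C; then KOH (1.5 equiv), same pot, 50 °C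
Reagents that add atoms: water O
Why: Carbonyl-assisted gold-catalysed alkyne hydration gives the 1,4-diketone regioselectively, and a base-mediated intramolecular aldol condensation (jasmone-type cyclopentenone annulation) closes the five-membered ring, while the epimerisable C1 stays trans to the C10 methyl, which is the more stable arrangement.

**Step 6**
Reactants: 12 (5R,6S,8S,8aR)-6-hydroxy-3,8-dimethyl-5-(prop-1-en-2-yl)-4,5,6,7,8,8a-hexahydroazulen-2(1H)-one
Product: 13 (5R,6R,8S,8aR)-3,8-dimethyl-2-oxo-5-(prop-1-en-2-yl)-1,2,4,5,6,7,8,8a-octahydroazulen-6-yl 2-methylprop-2-enoate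
Conditions: methacrylic acid (3 equiv), PPh3, DIAD, BHT (trace), toluene, 0 °C to rt
Reagents that add atoms: methacrylic acid C=C(C)C(=O)O
Why: In this Mitsunobu esterification, SN2 displacement of the alkoxyphosphonium group by methacrylate forms the C8–O ester bond with inversion (8α to 8β, cis to the C7 side chain), as in the menthol to neomenthyl ester inversion.

**Step 7**
Reactants: 13 (5R,6R,8S,8aR)-3,8-dimethyl-2-oxo-5-(prop-1-en-2-yl)-1,2,4,5,6,7,8,8a-octahydroazulen-6-yl 2-methylprop-2-enoate
Product: 15 (5S,6R,8S,8aR)-5-(2-acetoxypropan-2-yl)-3,8-dimethyl-2-oxo-1,2,4,5,6,7,8,8a-octahydroazulen-6-yl 2-methylprop-2-enoate, via dioxanylium triflate 14 (not isolated)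
Conditions: [N,N'-bis(3,5-di-tert-butylsalicylidene)cyclohexane-1,2-diaminato]cobalt, Co(C36H52N2O2) (divalent cobalt, 5 mol %), N-fluoro-2,4,6-trimethylpyridinium triflate (1.3 equiv), PhSiH3 (1.2 equiv), AcOH (10 equiv), PhCF3, 0 °C
Reagents that add atoms: acetic acid CC(=O)O
Why: Proposed new method: a trivalent cobalt hydride formed from the salen complex, the N-fluoropyridinium oxidant and PhSiH3 transfers a hydrogen atom to the CH2 terminus of the electron-rich 1,1-disubstituted alkene (the methacrylate and the tetrasubstituted enone undergo only reversible or no hydrogen-atom transfer), the tertiary C11 radical is captured by divalent cobalt and oxidised to a tetravalent alkylcobalt that ionises with help from the cis C8 ester carbonyl to the six-membered dioxanylium ion 14, and acetate opens this ion at the tertiary carbon in Prévost fashion to form the C11–OAc bond directly without touching C7 or C8; the closest known reaction types are cobalt-salen hydrogen-atom-transfer/radical-polar-crossover hydroalkoxylation and lactonisation of unactivated alkenes and the Prévost opening of acyloxonium ions, neither of which has been shown as a neighbouring-ester-assisted intermolecular acetoxylation next to an acrylate.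

**Compound list**
1 | cycloheptanone | O=C1CCCCCC1 | starting material
2 | cyclohepta-2,6-dien-1-one | O=C1C=CCCC=C1 | intermediate
3 | 1-bromobut-2-yne | CC#CCBr | starting material
4 | methylzinc (S)-3-methylcyclohepta-1,6-dien-1-olate | C[Zn]OC1=C[C@@H](C)CCC=C1 | intermediate
5 | (6S,7R)-7-(but-2-yn-1-yl)-6-methylcyclohept-2-en-1-one | C1C[C@H](C)[C@@H](CC#CC)C(=O)C=C1 | intermediate
6 | {[(6S,7R)-7-(but-2-yn-1-yl)-6-methylcyclohepta-1,3-dien-1-yl]oxy}trimethylsilane | C=1C[C@H](C)[C@@H](CC#CC)C(O[Si](C)(C)C)=CC=1 | intermediate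
7 | (4S,6S,7R)-7-(but-2-yn-1-yl)-4-hydroxy-6-methylcyclohept-2-en-1-one | O[C@H]1C[C@H](C)[C@@H](CC#CC)C(=O)C=C1 | intermediate
8 | (4S,6S,7R)-7-(but-2-yn-1-yl)-6-methyl-4-[(trimethylsilyl)oxy]cyclohept-2-en-1-one | C[Si](C)(C)O[C@H]1C[C@H](C)[C@@H](CC#CC)C(=O)C=C1 | intermediate
9 | (3R,4S,6S,7R)-7-(but-2-yn-1-yl)-6-methyl-3-(prop-1-en-2-yl)-1,4-bis[(trimethylsilyl)oxy]cyclohept-1-ene | C[Si](C)(C)O[C@H]1C[C@H](C)[C@@H](CC#CC)C(O[Si](C)(C)C)=C[C@@H]1C(C)=C | intermediate
10 | (2R,3S,5S,6R)-2-(but-2-yn-1-yl)-5-hydroxy-3-methyl-6-(prop-1-en-2-yl)cycloheptan-1-one | O[C@H]1C[C@H](C)[C@@H](CC#CC)C(=O)C[C@@H]1C(C)=C | intermediate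
11 | (2R,3S,5S,6R)-5-hydroxy-3-methyl-2-(2-oxobutyl)-6-(prop-1-en-2-yl)cycloheptan-1-one | O[C@H]1C[C@H](C)[C@@H](CC(=O)CC)C(=O)C[C@@H]1C(C)=C | intermediate
12 | (5R,6S,8S,8aR)-6-hydroxy-3,8-dimethyl-5-(prop-1-en-2-yl)-4,5,6,7,8,8a-hexahydroazulen-2(1H)-one | O[C@H]1C[C@H](C)[C@H]2CC(=O)C(C)=C2C[C@@H]1C(C)=C | intermediate
13 | (5R,6R,8S,8aR)-3,8-dimethyl-2-oxo-5-(prop-1-en-2-yl)-1,2,4,5,6,7,8,8a-octahydroazulen-6-yl 2-methylprop-2-enoate | C=C(C)C(=O)O[C@@H]1C[C@H](C)[C@H]2CC(=O)C(C)=C2C[C@@H]1C(C)=C | intermediate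
14 | cis-fused 4,4-dimethyl-2-(prop-1-en-2-yl)-1,3-dioxan-2-ylium triflate (O8 and O11 bridged by the methacryloyl carbon, ring stereocentres as in 13) | C=C(C)C=3O[C@@H]1C[C@H](C)[C@H]2CC(=O)C(C)=C2C[C@@H]1C(C)(C)[O+]=3.[O-]S(=O)(=O)C(F)(F)F | intermediate
15 | (5S,6R,8S,8aR)-5-(2-acetoxypropan-2-yl)-3,8-dimethyl-2-oxo-1,2,4,5,6,7,8,8a-octahydroazulen-6-yl 2-methylprop-2-enoate | C=C(C)C(=O)O[C@@H]1C[C@H](C)[C@H]2CC(=O)C(C)=C2C[C@@H]1C(C)(C)OC(C)=O | target

**Totals:** 7 steps in total; longest linear sequence 7 steps (1 → 15).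

**Steps most likely to fail**

Risk 1, step 3. Enolisation could take the α′-hydrogen at C1. Oxygen could also enter at C6 or from the β face. The fallback sets out from 5. Allylic oxidation with Pd(OH)2/C, t-BuOOH and K2CO3 in CH2Cl2 gives the enedione (5R,6S)-5-(but-2-yn-1-yl)-6-methylcyclohept-2-ene-1,4-dione F1. Its less hindered C8 carbonyl is then reduced under reagent control with the methyl oxazaborolidine (CBS) catalyst of the appropriate hand and catecholborane at −78 °C. This gives the 8α alcohol 7, where the route is rejoined.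

Risk 2, step 6. Methacrylic acid is a weak acid and the secondary alcohol is hindered, so elimination or retention could compete. The fallback sets out from 12. Dess–Martin oxidation gives the ketone (5R,8S,8aR)-3,8-dimethyl-5-(prop-1-en-2-yl)-4,5,8,8a-tetrahydroazulene-2,6(1H,7H)-dione F2. LiBH(s-Bu)3 at −78 °C attacks it from the α face, anti to the isopropenyl group. This gives the cis alcohol (5R,6R,8S,8aR)-6-hydroxy-3,8-dimethyl-5-(prop-1-en-2-yl)-4,5,6,7,8,8a-hexahydroazulen-2(1H)-one F3. Acylation with methacrylic anhydride, DMAP and Et3N then gives 13, where the route is rejoined.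

Risk 3, step 7 (the new step). The methacrylate could be reduced, proton loss could regenerate alkene, or acyl groups could scramble through 14. The fallback uses known polar chemistry and no metal hydride, and it sets out from 13. Markovnikov hydrochlorination with dry HCl in CH2Cl2 at −20 °C, as in the conversion of limonene to terpinyl chloride, gives the tertiary chloride (5S,6R,8S,8aR)-5-(2-chloropropan-2-yl)-3,8-dimethyl-2-oxo-1,2,4,5,6,7,8,8a-octahydroazulen-6-yl 2-methylprop-2-enoate F4. Silver-assisted acetolysis with AgOAc in AcOH at rt converts F4 into 15.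

**Further compounds**
F1 | step 3 | (5R,6S)-5-(but-2-yn-1-yl)-6-methylcyclohept-2-ene-1,4-dione | O=C1C[C@H](C)[C@@H](CC#CC)C(=O)C=C1
F2 | step 6 | (5R,8S,8aR)-3,8-dimethyl-5-(prop-1-en-2-yl)-4,5,8,8a-tetrahydroazulene-2,6(1H,7H)-dione | O=C1C[C@H](C)[C@H]2CC(=O)C(C)=C2C[C@@H]1C(C)=C
F3 | step 6 | (5R,6R,8S,8aR)-6-hydroxy-3,8-dimethyl-5-(prop-1-en-2-yl)-4,5,6,7,8,8a-hexahydroazulen-2(1H)-one | O[C@@H]1C[C@H](C)[C@H]2CC(=O)C(C)=C2C[C@@H]1C(C)=C
F4 | step 7 | (5S,6R,8S,8aR)-5-(2-chloropropan-2-yl)-3,8-dimethyl-2-oxo-1,2,4,5,6,7,8,8a-octahydroazulen-6-yl 2-methylprop-2-enoate | C=C(C)C(=O)O[C@@H]1C[C@H](C)[C@H]2CC(=O)C(C)=C2C[C@@H]1C(C)(C)Cl
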